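**Retrosynthetic overview**
1. Numbering: tetralin C1–C4, C4a, C5–C8, C8a (ring A aromatic, ring B saturated); C11 is the side-chain methine on C1, C12–C16 run to the ester oxygen, C20 is the methyl on C4.
2. The strategy rests on C4: a methyl-bearing benzylic methine of ring B bonded to C4a, the ring A carbon ortho to the C5 oxygen. The C4–C4a bond is therefore made last, by Markovnikov hydroarylation of a C4=C20 terminal alkene (C4a as arene nucleophile, C4 as cation equivalent).
3. Target ⇒ tetralin 20 (side-chain acylation, three deprotections) ⇒ key step ⇒ butenyl benzoate 19 ⇒ aryl bromide 16. The C8 carboxyl comes from Br/Li exchange and CO2 only after all enolate chemistry, because an ester ortho to the lactone-bearing carbon would be open to Dieckmann attack by the lactone enolate.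
4. 16 ⇒ C3–C4 by vinyl/iodide coupling; C12=C13 by cross-metathesis, then hydrogenation; C1 and C11 by rhodium-catalysed asymmetric aryl addition to 5,6-dihydro-2H-pyran-2-one and trans-selective lactone methylation; C15 from (S)-3-bromo-2-methylpropan-1-ol.
5. Ring order: ring A is bought, the lactone ring is a temporary stereocontrol scaffold that is opened, ring B is closed in step 15.

Key step: step 15

Remark (assumption): [3-(methoxymethoxy)phenyl]boronic acid 1 is taken as a catalogue compound; otherwise it is two steps from 3-bromophenol (MOMCl/i-Pr2NEt, then n-BuLi/B(Oi-Pr)3).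

**Route**

Step 1
Reactants: 1 [3-(methoxymethoxy)phenyl]boronic acid; 2 5,6-dihydro-2H-pyran-2-one
Product: 3 (4S)-4-[3-(methoxymethoxy)phenyl]oxan-2-one
Conditions: Rh(acac)(C2H4)2 (3 mol%), (S)-BINAP (3.3 mol%), 1 (2.5 equiv), dioxane/H2O 10:1, 100 °C
Reagents that add atoms: none
Why: Hayashi–Miyaura rhodium-catalysed asymmetric 1,4-addition, in which the aryl–rhodium/(S)-BINAP complex should add to one enantioface of the unsaturated lactone and set C1 as the 4S centre (sense of induction as for cyclic enones; the ligand antipode is used if it proves opposite), a meta-substituted boronic acid without ortho groups being a well-behaved partner.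

Step 2
Reactants: 3 (4S)-4-[3-(methoxymethoxy)phenyl]oxan-2-one
Product: 5 (3R,4S)-4-[3-(methoxymethoxy)phenyl]-3-methyloxan-2-one (3,4-trans), via lithium enolate 4 (not isolated)
Conditions: LDA (1.1 equiv), THF, −78 °C; MeI (3 equiv), −78 → −40 °C
Reagents that add atoms: iodomethane, CI
Why: Kinetic lactone enolate alkylation, in which iodomethane should approach the half-chair enolate anti to the adjacent aryl group, giving the 3,4-trans lactone and thereby the C11 centre, with no aryl ester yet present for the enolate to attack.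

Step 3
Reactants: 5 (3R,4S)-4-[3-(methoxymethoxy)phenyl]-3-methyloxan-2-one
Product: 6 (3R,4S)-4-[3-(methoxymethoxy)phenyl]-3-methyloxan-2-ol (lactol, anomer mixture)
Conditions: i-Bu2AlH (1.1 equiv), CH2Cl2, −78 °C; Rochelle salt work-up
Reagents that add atoms: none
Why: Partial lactone reduction with i-Bu2AlH at −78 °C stops at the lactol because the tetrahedral aluminium hemiacetal is stable until work-up, and no stereocentre is touched.

Step 4
Reactants: 6 (3R,4S)-4-[3-(methoxymethoxy)phenyl]-3-methyloxan-2-ol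
Product: 7 (3S,4S)-3-[3-(methoxymethoxy)phenyl]-4-methylhex-5-en-1-ol
Conditions: Ph3PCH3Br (3.5 equiv), KOt-Bu (3.3 equiv), THF, 0 °C → rt
Reagents that add atoms: methyltriphenylphosphonium bromide, C[P+](c1ccccc1)(c1ccccc1)c1ccccc1.[Br-]
Why: Wittig methylenation of the open hydroxy-aldehyde form of the lactol with a non-stabilised ylide, which should outrun epimerisation at C11, leaves the C3 hydroxyl free and so tells the two chain ends apart without a protecting group.

Step 5
Reactants: 8 (S)-3-bromo-2-methylpropan-1-ol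
Product: 9 (S)-(3-bromo-2-methylpropoxy)(tert-butyl)dimethylsilane
Conditions: TBSCl, imidazole, CH2Cl2, 0 °C → rt
Reagents that add atoms: tert-butyldimethylsilyl chloride, CC(C)(C)[Si](C)(C)Cl
Why: Standard silyl ether formation at a primary alcohol; the stereocentre is not involved.

Step 6
Reactants: 9 (S)-(3-bromo-2-methylpropoxy)(tert-butyl)dimethylsilane
Product: 10 (S)-tert-butyl(3-iodo-2-methylpropoxy)dimethylsilane
Conditions: NaI, acetone, reflux
Reagents that add atoms: sodium iodide, [Na+].[I-]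
Why: Finkelstein halide exchange (SN2 at the primary carbon) gives the more reactive iodide for the copper-catalysed coupling and leaves C15 untouched.

Step 7
Reactants: 10 (S)-tert-butyl(3-iodo-2-methylpropoxy)dimethylsilane
Product: 11 (R)-tert-butyldimethyl[(2-methylpent-4-en-1-yl)oxy]silane
Conditions: CH2=CHMgBr (3 equiv), CuI (20 mol%), THF, −30 → 0 °C
Reagents that add atoms: vinylmagnesium bromide, C=C[Mg]Br
Why: Copper-catalysed cross-coupling of a vinyl Grignard reagent with a primary alkyl iodide forms the C13–C14 bond, the stereocentre lying β to the reacting carbon and being retained (the descriptor changes only by priority).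

Step 8
Reactants: 7 (3S,4S)-3-[3-(methoxymethoxy)phenyl]-4-methylhex-5-en-1-ol; 11 (R)-tert-butyldimethyl[(2-methylpent-4-en-1-yl)oxy]silane
Product: 12 (3S,4S,8R)-9-[(tert-butyldimethylsilyl)oxy]-3-[3-(methoxymethoxy)phenyl]-4,8-dimethylnon-5-en-1-ol (E/Z mixture, E drawn)
Conditions: second-generation Hoveyda–Grubbs catalyst (5 mol%), 11 (3 equiv), CH2Cl2, 40 °C
Reagents that add atoms: none
Why: Olefin cross-metathesis, in which the allylically branched alkene of 7 should not homodimerise, so an excess of the unhindered partner 11 should give the C12=C13 cross product with loss of ethene, the alkene geometry being irrelevant because it is hydrogenated next.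

Step 9
Reactants: 12 (3S,4S,8R)-9-[(tert-butyldimethylsilyl)oxy]-3-[3-(methoxymethoxy)phenyl]-4,8-dimethylnon-5-en-1-ol
Product: 13 (3S,4S,8R)-9-[(tert-butyldimethylsilyl)oxy]-3-[3-(methoxymethoxy)phenyl]-4,8-dimethylnonan-1-ol
Conditions: H2 (1 atm), palladium on carbon (10 wt%), EtOAc, rt
Reagents that add atoms: none
Why: Heterogeneous catalytic hydrogenation saturates the only alkene, while the aryl MOM ether, the silyl ether and the stereocentres are inert.

Step 10
Reactants: 13 (3S,4S,8R)-9-[(tert-butyldimethylsilyl)oxy]-3-[3-(methoxymethoxy)phenyl]-4,8-dimethylnonan-1-ol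
Product: 14 (3S,4S,8R)-3-[2-bromo-5-(methoxymethoxy)phenyl]-9-[(tert-butyldimethylsilyl)oxy]-4,8-dimethylnonan-1-ol
Conditions: NBS (1.05 equiv), MeCN, 0 °C, dark
Reagents that add atoms: N-bromosuccinimide, O=C1CCC(=O)N1Br
Why: Electrophilic aromatic bromination with NBS in acetonitrile should go para to the alkoxy group, which is the C8 position ortho to the side chain, and is run while no alkene is in the molecule.

Step 11
Reactants: 14 (3S,4S,8R)-3-[2-bromo-5-(methoxymethoxy)phenyl]-9-[(tert-butyldimethylsilyl)oxy]-4,8-dimethylnonan-1-ol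
Product: 15 {[(2R,6S,7S)-7-[2-bromo-5-(methoxymethoxy)phenyl]-9-iodo-2,6-dimethylnonyl]oxy}(tert-butyl)dimethylsilane
Conditions: I2, PPh3, imidazole, CH2Cl2, 0 °C → rt
Reagents that add atoms: iodine, II
Why: Appel-type iodination converts the primary C3 alcohol into the iodide under buffered conditions that spare the silyl ether and the acetal.

Step 12
Reactants: 15 {[(2R,6S,7S)-7-[2-bromo-5-(methoxymethoxy)phenyl]-9-iodo-2,6-dimethylnonyl]oxy}(tert-butyl)dimethylsilane
Product: 16 {[(2R,6S,7S)-7-[2-bromo-5-(methoxymethoxy)phenyl]-2,6-dimethylundec-10-en-1-yl]oxy}(tert-butyl)dimethylsilane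
Conditions: CH2=CHMgBr (3 equiv), CuI (20 mol%), THF, −30 → 0 °C
Reagents that add atoms: vinylmagnesium bromide, C=C[Mg]Br
Why: Copper-catalysed coupling of vinylmagnesium bromide with the unhindered primary iodide forms the C3–C4 bond and completes the but-3-enyl arm, the aryl bromide being inert to the Grignard reagent at low temperature.

Step 13
Reactants: 16 {[(2R,6S,7S)-7-[2-bromo-5-(methoxymethoxy)phenyl]-2,6-dimethylundec-10-en-1-yl]oxy}(tert-butyl)dimethylsilane
Product: 18 2-[(5S,6S,10R)-11-[(tert-butyldimethylsilyl)oxy]-6,10-dimethylundec-1-en-5-yl]-4-(methoxymethoxy)benzoic acid, via aryllithium 17 (not isolated)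
Conditions: t-BuLi (2.1 equiv), THF, −78 °C; CO2 (g), −78 °C → rt; cold 0.5 M HCl to pH 4
Reagents that add atoms: carbon dioxide, O=C=O
Why: Bromine–lithium exchange with t-BuLi at −78 °C is faster than directed lithiation or addition to the remote alkene, and the aryllithium is trapped by CO2 (carboxylation) to place the C8 carboxyl.

Step 14
Reactants: 18 2-[(5S,6S,10R)-11-[(tert-butyldimethylsilyl)oxy]-6,10-dimethylundec-1-en-5-yl]-4-(methoxymethoxy)benzoic acid
Product: 19 2-(trimethylsilyl)ethyl 2-[(5S,6S,10R)-11-[(tert-butyldimethylsilyl)oxy]-6,10-dimethylundec-1-en-5-yl]-4-(methoxymethoxy)benzoate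
Conditions: Me3SiCH2CH2OH (2 equiv), EDC·HCl, DMAP, CH2Cl2, rt
Reagents that add atoms: 2-(trimethylsilyl)ethanol, C[Si](C)(C)CCO
Why: Steglich esterification (carbodiimide/DMAP) installs the fluoride-labile 2-(trimethylsilyl)ethyl ester needed for a mild end game.

Step 15
Reactants: 19 2-(trimethylsilyl)ethyl 2-[(5S,6S,10R)-11-[(tert-butyldimethylsilyl)oxy]-6,10-dimethylundec-1-en-5-yl]-4-(methoxymethoxy)benzoate
Product: 20 2-(trimethylsilyl)ethyl (5R,8S)-8-[(2S,6R)-7-[(tert-butyldimethylsilyl)oxy]-6-methylheptan-2-yl]-4-(methoxymethoxy)-5-methyl-5,6,7,8-tetrahydronaphthalene-1-carboxylate (1,4-trans tetralin)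
Conditions: [N,N′-bis(3,5-di-tert-butylsalicylidene)cyclohexane-1,2-diaminato]cobalt (divalent cobalt, 5 mol%; both antipodes screened), N-fluoro-2,4,6-trimethylpyridinium tetrafluoroborate (2 equiv), PhSiH3 (1.5 equiv), PhCF3, 0 °C → rt, argon
Reagents that add atoms: none
Why: The N-fluoropyridinium salt oxidises the divalent cobalt salen complex and PhSiH3 turns it into a cobalt hydride, which transfers a hydrogen atom to the terminal carbon C20; the secondary C4 radical is captured by cobalt and oxidised to an alkyl complex of tetravalent cobalt that acts as a C4 cation equivalent. The closest known reaction type is the cobalt salen catalysed hydrogen-atom-transfer hydroarylation of unactivated alkenes, a radical–polar crossover Friedel–Crafts alkylation. Ring B closes in a 6-exo mode by attack of C4a, the only free arene carbon ortho to the tether and activated by the ortho methoxymethoxy group, and loss of the proton to the collidine released restores ring A. The new C4 stereocentre is set under substrate control in the ring-closing transition state: peri strain with the C8 ester should hold the C1 side chain pseudoaxial and peri strain with the C5 ether should push the incoming C4 methyl pseudoaxial, and only the 1,4-trans arrangement allows both in one half-chair. The step needs Markovnikov regioselectivity, which follows from hydrogen-atom transfer to the terminal carbon, and 1,4-trans diastereoselectivity, which rests on the two peri substituents and is the main uncertainty. The near-neutral conditions should spare the silyl ether, the acetal and the ester, and the metal-bound cation should avoid the hydride shifts of a free secondary cation.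

Step 16
Reactants: 20 2-(trimethylsilyl)ethyl (5R,8S)-8-[(2S,6R)-7-[(tert-butyldimethylsilyl)oxy]-6-methylheptan-2-yl]-4-(methoxymethoxy)-5-methyl-5,6,7,8-tetrahydronaphthalene-1-carboxylate
Product: 21 2-(trimethylsilyl)ethyl (5R,8S)-8-[(2S,6R)-7-hydroxy-6-methylheptan-2-yl]-4-(methoxymethoxy)-5-methyl-5,6,7,8-tetrahydronaphthalene-1-carboxylate
Conditions: CSA (0.2 equiv), MeOH/CH2Cl2 1:1, 0 °C
Reagents that add atoms: none
Why: Acid-catalysed methanolysis cleaves the primary alkyl TBS ether much faster than the aryl MOM ether or the hindered benzoate.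

Step 17
Reactants: 21 2-(trimethylsilyl)ethyl (5R,8S)-8-[(2S,6R)-7-hydroxy-6-methylheptan-2-yl]-4-(methoxymethoxy)-5-methyl-5,6,7,8-tetrahydronaphthalene-1-carboxylate; 22 4-methylpent-3-enoic acid
Product: 23 2-(trimethylsilyl)ethyl (5R,8S)-4-(methoxymethoxy)-5-methyl-8-[(2S,6R)-6-methyl-7-[(4-methylpent-3-enoyl)oxy]heptan-2-yl]-5,6,7,8-tetrahydronaphthalene-1-carboxylate
Conditions: 22 (1.5 equiv), PPh3, DIAD, THF, 0 °C → rt
Reagents that add atoms: none
Why: Mitsunobu esterification activates the alcohol and not the acid, so the β,γ-unsaturated acid never becomes an acylating species whose α-protons could lead to alkene migration, and the primary carbon bears no stereocentre.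

Step 18
Reactants: 23 2-(trimethylsilyl)ethyl (5R,8S)-4-(methoxymethoxy)-5-methyl-8-[(2S,6R)-6-methyl-7-[(4-methylpent-3-enoyl)oxy]heptan-2-yl]-5,6,7,8-tetrahydronaphthalene-1-carboxylate
Product: 25 2-(trimethylsilyl)ethyl (5R,8S)-4-hydroxy-5-methyl-8-[(2S,6R)-6-methyl-7-[(4-methylpent-3-enoyl)oxy]heptan-2-yl]-5,6,7,8-tetrahydronaphthalene-1-carboxylate, via aryl trimethylsilyl ether 24 (not isolated)
Conditions: TMSOTf (2 equiv), 2,2′-bipyridyl (3 equiv), MeCN, 0 °C → rt; then H2O, NaHCO3 work-up
Reagents that add atoms: none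
Why: Silyl triflate/2,2′-bipyridyl cleavage of an aromatic MOM ether proceeds through the aryl silyl ether and a pyridinium salt under buffered, non-protic conditions, which should leave both esters and the trisubstituted alkene alone.

Step 19
Reactants: 25 2-(trimethylsilyl)ethyl (5R,8S)-4-hydroxy-5-methyl-8-[(2S,6R)-6-methyl-7-[(4-methylpent-3-enoyl)oxy]heptan-2-yl]-5,6,7,8-tetrahydronaphthalene-1-carboxylate
Product: 26 (5R,8S)-4-hydroxy-5-methyl-8-[(2S,6R)-6-methyl-7-[(4-methylpent-3-enoyl)oxy]heptan-2-yl]-5,6,7,8-tetrahydronaphthalene-1-carboxylic acid (target, CNP0545998.1)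
Conditions: (Me2N)3S+ Me3SiF2− (TASF, 3 equiv), DMF, 0 °C → rt; cold 0.5 M HCl to pH 3–4
Reagents that add atoms: none
Why: Fluoride attacks silicon and the 2-(trimethylsilyl)ethyl ester fragments by β-elimination to carboxylate, ethene and Me3SiF, the phenol buffering the basicity of fluoride so that the β,γ-alkene should not migrate.

**Compound list**
1 | [3-(methoxymethoxy)phenyl]boronic acid | COCOc1cccc(c1)B(O)O | starting material
2 | 5,6-dihydro-2H-pyran-2-one | O=C1OCCC=C1 | starting material
3 | (4S)-4-[3-(methoxymethoxy)phenyl]oxan-2-one | O=C1C[C@H](CCO1)c2cccc(OCOC)c2 | intermediate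
4 | lithium enolate of lactone 3 | [Li]OC1=C[C@H](CCO1)c2cccc(OCOC)c2 | intermediate (not isolated)
5 | (3R,4S)-4-[3-(methoxymethoxy)phenyl]-3-methyloxan-2-one | O=C1[C@H](C)[C@H](CCO1)c2cccc(OCOC)c2 | intermediate
6 | (3R,4S)-4-[3-(methoxymethoxy)phenyl]-3-methyloxan-2-ol (anomer mixture) | OC1[C@H](C)[C@H](CCO1)c2cccc(OCOC)c2 | intermediate
7 | (3S,4S)-3-[3-(methoxymethoxy)phenyl]-4-methylhex-5-en-1-ol | C=C[C@H](C)[C@H](CCO)c1cccc(OCOC)c1 | intermediate
8 | (S)-3-bromo-2-methylpropan-1-ol | OC[C@H](C)CBr | starting material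
9 | (S)-(3-bromo-2-methylpropoxy)(tert-butyl)dimethylsilane | CC(C)(C)[Si](C)(C)OC[C@H](C)CBr | intermediate
10 | (S)-tert-butyl(3-iodo-2-methylpropoxy)dimethylsilane | CC(C)(C)[Si](C)(C)OC[C@H](C)CI | intermediate
11 | (R)-tert-butyldimethyl[(2-methylpent-4-en-1-yl)oxy]silane | CC(C)(C)[Si](C)(C)OC[C@H](C)CC=C | intermediate
12 | (3S,4S,8R)-9-[(tert-butyldimethylsilyl)oxy]-3-[3-(methoxymethoxy)phenyl]-4,8-dimethylnon-5-en-1-ol (E drawn) | CC(C)(C)[Si](C)(C)OC[C@H](C)C/C=C/[C@H](C)[C@H](CCO)c1cccc(OCOC)c1 | intermediate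
13 | (3S,4S,8R)-9-[(tert-butyldimethylsilyl)oxy]-3-[3-(methoxymethoxy)phenyl]-4,8-dimethylnonan-1-ol | CC(C)(C)[Si](C)(C)OC[C@H](C)CCC[C@H](C)[C@H](CCO)c1cccc(OCOC)c1 | intermediate
14 | (3S,4S,8R)-3-[2-bromo-5-(methoxymethoxy)phenyl]-9-[(tert-butyldimethylsilyl)oxy]-4,8-dimethylnonan-1-ol | CC(C)(C)[Si](C)(C)OC[C@H](C)CCC[C@H](C)[C@H](CCO)c1cc(OCOC)ccc1Br | intermediate
15 | {[(2R,6S,7S)-7-[2-bromo-5-(methoxymethoxy)phenyl]-9-iodo-2,6-dimethylnonyl]oxy}(tert-butyl)dimethylsilane | CC(C)(C)[Si](C)(C)OC[C@H](C)CCC[C@H](C)[C@H](CCI)c1cc(OCOC)ccc1Br | intermediate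
16 | {[(2R,6S,7S)-7-[2-bromo-5-(methoxymethoxy)phenyl]-2,6-dimethylundec-10-en-1-yl]oxy}(tert-butyl)dimethylsilane | CC(C)(C)[Si](C)(C)OC[C@H](C)CCC[C@H](C)[C@H](CCC=C)c1cc(OCOC)ccc1Br | intermediate
17 | aryllithium from 16 (Li in place of Br) | CC(C)(C)[Si](C)(C)OC[C@H](C)CCC[C@H](C)[C@H](CCC=C)c1cc(OCOC)ccc1[Li] | intermediate (not isolated)
18 | 2-[(5S,6S,10R)-11-[(tert-butyldimethylsilyl)oxy]-6,10-dimethylundec-1-en-5-yl]-4-(methoxymethoxy)benzoic acid | CC(C)(C)[Si](C)(C)OC[C@H](C)CCC[C@H](C)[C@H](CCC=C)c1cc(OCOC)ccc1C(=O)O | intermediate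
19 | 2-(trimethylsilyl)ethyl 2-[(5S,6S,10R)-11-[(tert-butyldimethylsilyl)oxy]-6,10-dimethylundec-1-en-5-yl]-4-(methoxymethoxy)benzoate | CC(C)(C)[Si](C)(C)OC[C@H](C)CCC[C@H](C)[C@H](CCC=C)c1cc(OCOC)ccc1C(=O)OCC[Si](C)(C)C | intermediate (key-step precursor)
20 | 2-(trimethylsilyl)ethyl (5R,8S)-8-[(2S,6R)-7-[(tert-butyldimethylsilyl)oxy]-6-methylheptan-2-yl]-4-(methoxymethoxy)-5-methyl-5,6,7,8-tetrahydronaphthalene-1-carboxylate | CC(C)(C)[Si](C)(C)OC[C@H](C)CCC[C@H](C)[C@@H]1CC[C@@H](C)c2c(OCOC)ccc(C(=O)OCC[Si](C)(C)C)c21 | intermediate (key-step product)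
21 | 2-(trimethylsilyl)ethyl (5R,8S)-8-[(2S,6R)-7-hydroxy-6-methylheptan-2-yl]-4-(methoxymethoxy)-5-methyl-5,6,7,8-tetrahydronaphthalene-1-carboxylate | OC[C@H](C)CCC[C@H](C)[C@@H]1CC[C@@H](C)c2c(OCOC)ccc(C(=O)OCC[Si](C)(C)C)c21 | intermediate
22 | 4-methylpent-3-enoic acid | CC(C)=CCC(=O)O | starting material
23 | 2-(trimethylsilyl)ethyl (5R,8S)-4-(methoxymethoxy)-5-methyl-8-[(2S,6R)-6-methyl-7-[(4-methylpent-3-enoyl)oxy]heptan-2-yl]-5,6,7,8-tetrahydronaphthalene-1-carboxylate | CC(C)=CCC(=O)OC[C@H](C)CCC[C@H](C)[C@@H]1CC[C@@H](C)c2c(OCOC)ccc(C(=O)OCC[Si](C)(C)C)c21 | intermediate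
24 | aryl trimethylsilyl ether of 25 | CC(C)=CCC(=O)OC[C@H](C)CCC[C@H](C)[C@@H]1CC[C@@H](C)c2c(O[Si](C)(C)C)ccc(C(=O)OCC[Si](C)(C)C)c21 | intermediate (not isolated)
25 | 2-(trimethylsilyl)ethyl (5R,8S)-4-hydroxy-5-methyl-8-[(2S,6R)-6-methyl-7-[(4-methylpent-3-enoyl)oxy]heptan-2-yl]-5,6,7,8-tetrahydronaphthalene-1-carboxylate | CC(C)=CCC(=O)OC[C@H](C)CCC[C@H](C)[C@@H]1CC[C@@H](C)c2c(O)ccc(C(=O)OCC[Si](C)(C)C)c21 | intermediate
26 | (5R,8S)-4-hydroxy-5-methyl-8-[(2S,6R)-6-methyl-7-[(4-methylpent-3-enoyl)oxy]heptan-2-yl]-5,6,7,8-tetrahydronaphthalene-1-carboxylic acid | CC(C)=CCC(=O)OC[C@H](C)CCC[C@H](C)[C@@H]1CC[C@@H](C)c2c(O)ccc(C(=O)O)c21 | target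

**Count**
Total steps: 19. Longest linear sequence: 16 (steps 1–4 and 8–19); the side branch (steps 5–7) joins at step 8.

**Steps most likely to fail**

Step 15 (key step). The ring closure may discriminate poorly between the two faces, giving the 1,4-cis isomer. The ester-deactivated arene may also capture the C4 cation equivalent so slowly that fluoride capture or alkene isomerisation wins. The fallback sets out from 19 and fixes C4 by reagent control. The alkene is epoxidised (mCPBA, NaHCO3, CH2Cl2) to the oxirane F1 as both C4 epimers. Hydrolytic kinetic resolution with the acetate of the trivalent cobalt salen complex, (salen)Co(OAc), and 0.55 equiv of water follows, with the catalyst antipode chosen so that the 4S epimer is hydrolysed. It leaves the (4R)-oxirane F2 and turns the other epimer into the diol F3, which is separated. Epoxy–arene Friedel–Crafts cyclisation of the (4R)-oxirane (HFIP, 0 °C → rt; SnCl4 in CH2Cl2 at −78 °C if more activation is needed) opens the oxirane 6-exo at C4 with inversion and gives the C4 hydroxymethyl tetralin F4. Iodination (I2, PPh3, imidazole) gives the iodomethyl tetralin F5, and Bu3SnH/AIBN (toluene, 80 °C) reduces it to the C4 methyl group. The sequence comes back to the route at 20.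

Step 8. Metathesis at the allylically branched alkene of 7 may be slow, so that the catalyst decays and the partner merely homodimerises. The fallback sets out from lactol 6 and uses iodide 10, so steps 4 and 7 are not needed. Ohira–Bestmann homologation (dimethyl (1-diazo-2-oxopropyl)phosphonate, K2CO3, MeOH) gives the alkynol F6. Its dianion (n-BuLi, 2.1 equiv, THF/DMPU, −78 °C → rt) is alkylated at carbon with iodide 10 to give the internal alkyne F7. Hydrogenation (H2, palladium on carbon, EtOAc) saturates the alkyne and comes back to the route at 13.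

Step 18. The silyl triflate may ionise the trisubstituted alkene of the 4-methylpent-3-enoate (lactonisation with loss of the side chain, or alkene migration), or the acetal cleavage may stall. The fallback sets out from 20 and removes both acid-labile groups before the acyl group is on. HCl in MeOH (rt → 40 °C) cleaves the TBS ether and the MOM ether and gives the phenol–alcohol F8 with the 2-(trimethylsilyl)ethyl ester intact. Mitsunobu esterification with 22 (PPh3, DIAD, THF, 0 °C) should then acylate only the primary alcohol, because the carboxylic acid is far more acidic than the phenol and is the pronucleophile. This gives 25 directly and comes back to the route before step 19.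

**Further compounds**
F1 | step 15 | 2-(trimethylsilyl)ethyl 2-[(3S,4S,8R)-9-[(tert-butyldimethylsilyl)oxy]-4,8-dimethyl-1-(oxiran-2-yl)nonan-3-yl]-4-(methoxymethoxy)benzoate (both oxirane epimers) | CC(C)(C)[Si](C)(C)OC[C@H](C)CCC[C@H](C)[C@H](CCC1CO1)c2cc(OCOC)ccc2C(=O)OCC[Si](C)(C)C
F2 | step 15 | 2-(trimethylsilyl)ethyl 2-[(3S,4S,8R)-9-[(tert-butyldimethylsilyl)oxy]-4,8-dimethyl-1-[(2R)-oxiran-2-yl]nonan-3-yl]-4-(methoxymethoxy)benzoate | CC(C)(C)[Si](C)(C)OC[C@H](C)CCC[C@H](C)[C@H](CC[C@@H]1CO1)c2cc(OCOC)ccc2C(=O)OCC[Si](C)(C)C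
F3 | step 15 | 2-(trimethylsilyl)ethyl 2-[(2S,5S,6S,10R)-11-[(tert-butyldimethylsilyl)oxy]-1,2-dihydroxy-6,10-dimethylundecan-5-yl]-4-(methoxymethoxy)benzoate (diol of the unwanted epimer) | CC(C)(C)[Si](C)(C)OC[C@H](C)CCC[C@H](C)[C@H](CC[C@H](O)CO)c2cc(OCOC)ccc2C(=O)OCC[Si](C)(C)C
F4 | step 15 | 2-(trimethylsilyl)ethyl (5R,8S)-8-[(2S,6R)-7-[(tert-butyldimethylsilyl)oxy]-6-methylheptan-2-yl]-5-(hydroxymethyl)-4-(methoxymethoxy)-5,6,7,8-tetrahydronaphthalene-1-carboxylate | CC(C)(C)[Si](C)(C)OC[C@H](C)CCC[C@H](C)[C@@H]1CC[C@@H](CO)c2c(OCOC)ccc(C(=O)OCC[Si](C)(C)C)c21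
F5 | step 15 | 2-(trimethylsilyl)ethyl (5R,8S)-8-[(2S,6R)-7-[(tert-butyldimethylsilyl)oxy]-6-methylheptan-2-yl]-5-(iodomethyl)-4-(methoxymethoxy)-5,6,7,8-tetrahydronaphthalene-1-carboxylate | CC(C)(C)[Si](C)(C)OC[C@H](C)CCC[C@H](C)[C@@H]1CC[C@@H](CI)c2c(OCOC)ccc(C(=O)OCC[Si](C)(C)C)c21
F6 | step 8 | (3S,4R)-3-[3-(methoxymethoxy)phenyl]-4-methylhex-5-yn-1-ol | C#C[C@H](C)[C@H](CCO)c1cccc(OCOC)c1
F7 | step 8 | (3S,4R,8R)-9-[(tert-butyldimethylsilyl)oxy]-3-[3-(methoxymethoxy)phenyl]-4,8-dimethylnon-5-yn-1-ol | CC(C)(C)[Si](C)(C)OC[C@H](C)CC#C[C@H](C)[C@H](CCO)c1cccc(OCOC)c1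
F8 | step 18 | 2-(trimethylsilyl)ethyl (5R,8S)-4-hydroxy-8-[(2S,6R)-7-hydroxy-6-methylheptan-2-yl]-5-methyl-5,6,7,8-tetrahydronaphthalene-1-carboxylate | OC[C@H](C)CCC[C@H](C)[C@@H]1CC[C@@H](C)c2c(O)ccc(C(=O)OCC[Si](C)(C)C)c21
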